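**Retrosynthetic overview**
1. Target 9 ⇐ iminium salt 8 (hydride quench) ⇐ enaminone lactam 7 + POBr3: the C2–Br comes from the lactam C=O and the CH2NMe2 arm from an enaminone, in one flask, so there is no Mannich reaction and no bromination of an indole.
2. 7 ⇐ 5,6-dibromooxindole 5 by aminomethylenation with DMF dimethyl acetal (which also blocks C3), then N-methylation.
3. 5 ⇐ nitroaryl acetate 3 by nitro reduction and lactamisation; 3 ⇐ 1,2-dibromo-4-nitrobenzene 1 + tert-butyl chloroacetate 2 by vicarious nucleophilic substitution of hydrogen.
4. Ring order: the benzene ring is bought with both aryl bromines in place; the five-membered ring is closed as a lactam (step 2) and becomes the aromatic pyrrole ring only in the last step.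

Assumption: the target has no stereocentre and is achiral, so no enantiocontrol is needed; the only stereo-element on the way is the enamine C=C geometry of 6 and 7, which is erased in step 5.

**Step 1**
Reactants: 1 1,2-dibromo-4-nitrobenzene; 2 tert-butyl chloroacetate
Product: 3 tert-butyl 2-(4,5-dibromo-2-nitrophenyl)acetate
Conditions: KOtBu (2.5 equiv), DMF, −40 → −20 °C; then aq. HCl
Reagents that add atoms: none
Why: Vicarious nucleophilic substitution of hydrogen (Makosza reaction), in which the α-chloro ester carbanion adds at the only unhindered C–H ortho to NO2 (para is blocked by Br, the other ortho site is flanked by Br) and base-induced loss of HCl from the adduct outruns SNAr displacement of bromide; no stereocentre is formed.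

**Step 2**
Reactants: 3 tert-butyl 2-(4,5-dibromo-2-nitrophenyl)acetate
Product: 5 5,6-dibromoindolin-2-one, via amino ester 4 (not isolated)
Conditions: Fe powder (6 equiv), AcOH, 100 °C; then TsOH·H2O (cat.), 110 °C
Reagents that add atoms: none
Why: Béchamp-type iron/acetic acid nitro reduction leaves aryl bromides untouched, and the resulting aniline acylates on the neighbouring ester under hot acid (5-exo-trig lactamisation); no stereocentre is formed.

**Step 3**
Reactants: 5 5,6-dibromoindolin-2-one
Product: 6 (E)-5,6-dibromo-3-[(dimethylamino)methylidene]indolin-2-one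
Conditions: Me2NCH(OMe)2 (1.5 equiv), THF, 60 °C
Reagents that add atoms: N,N-dimethylformamide dimethyl acetal, COC(OC)N(C)C
Why: Knoevenagel-type aminomethylenation of the acidic C3 methylene by the amide acetal gives a push–pull enaminone that carries the future CH2NMe2 carbon and nitrogen and blocks C3; only an alkene geometry arises (E expected, possibly with some Z, irrelevant later).

**Step 4**
Reactants: 6 (E)-5,6-dibromo-3-[(dimethylamino)methylidene]indolin-2-one
Product: 7 (E)-5,6-dibromo-3-[(dimethylamino)methylidene]-1-methylindolin-2-one
Conditions: NaH (1.1 equiv), DMF, 0 °C; MeI (1.1 equiv), 0 °C → rt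
Reagents that add atoms: iodomethane, CI
Why: With C3 blocked the lactam N–H is the only acidic site, so its sodium salt undergoes SN2 N-alkylation (amide-anion alkylation), while the enamine nitrogen is a non-nucleophilic vinylogous amide and is not quaternised; no stereocentre is formed.

**Step 5**
Reactants: 7 (E)-5,6-dibromo-3-[(dimethylamino)methylidene]-1-methylindolin-2-one
Product: 9 2,5,6-tribromo-1-methylgramine, via iminium salt 8 (not isolated)
Conditions: POBr3 (1.2 equiv), ClCH2CH2Cl, 0 → 70 °C; then −10 °C, NaBH4 (5 equiv), MeOH added slowly; aq. NaOH work-up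
Reagents that add atoms: phosphorus oxybromide, O=P(Br)(Br)Br
Why: Proposed new method: an interrupted Vilsmeier–Haack haloformylation with reductive quench, in which POBr3 O-phosphorylates the vinylogous carbamoyl oxygen of 7, the ring aromatises to a 2-(phosphoryloxy)indol-3-yl methyleneiminium, bromide displaces dibromophosphate at C2 by addition–elimination to give 8, and borohydride then adds to the exocyclic iminium carbon (restoring the neutral aromatic indole, which is why attack at C2 is disfavoured) in place of the usual water quench; the closest known reactions are the Vilsmeier haloformylation of oxindoles to 2-haloindole-3-carbaldehydes and the NaBH4 reduction of Vilsmeier iminium salts to dimethylaminomethyl arenes; no stereocentre is formed.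

**Compound list**
1 | 1,2-dibromo-4-nitrobenzene | O=[N+]([O-])c1ccc(Br)c(Br)c1 | starting material
2 | tert-butyl chloroacetate | CC(C)(C)OC(=O)CCl | starting material
3 | tert-butyl 2-(4,5-dibromo-2-nitrophenyl)acetate | CC(C)(C)OC(=O)Cc1cc(Br)c(Br)cc1[N+](=O)[O-] | intermediate
4 | tert-butyl 2-(2-amino-4,5-dibromophenyl)acetate | CC(C)(C)OC(=O)Cc1cc(Br)c(Br)cc1N | intermediate
5 | 5,6-dibromoindolin-2-one | O=C1Cc2cc(Br)c(Br)cc2N1 | intermediate
6 | (E)-5,6-dibromo-3-[(dimethylamino)methylidene]indolin-2-one | CN(C)/C=C1/C(=O)Nc2cc(Br)c(Br)cc21 | intermediate
7 | (E)-5,6-dibromo-3-[(dimethylamino)methylidene]-1-methylindolin-2-one | CN(C)/C=C1/C(=O)N(C)c2cc(Br)c(Br)cc21 | intermediate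
8 | N-[(2,5,6-tribromo-1-methyl-1H-indol-3-yl)methylidene]-N-methylmethanaminium dibromophosphate | C[N+](C)=Cc1c(Br)n(C)c2cc(Br)c(Br)cc12.[O-]P(=O)(Br)Br | intermediate
9 | 2,5,6-tribromo-1-methylgramine, 1-(2,5,6-tribromo-1-methyl-1H-indol-3-yl)-N,N-dimethylmethanamine (achiral) | CN(C)Cc1c(Br)n(C)c2cc(Br)c(Br)cc12 | target

**Totals**
Total step count: 5. Longest linear sequence: 5 steps (1 → 3 → 5 → 6 → 7 → 9).

**Steps most likely to fail, each with a fallback**

Step 5 (one-pot deoxybromination and hydride quench; risks are attack of methanol or hydride at C2 and interference of phosphorus residues with the borohydride). The fallback sets out from 8 (made from 7 as in step 5) and comes back at 9. The hydride quench is replaced by a water quench and a separate C–N bond-forming step. The reaction mixture is poured into cold aqueous NaOAc, which hydrolyses the iminium to 2,5,6-tribromo-1-methyl-1H-indole-3-carbaldehyde F1, an isolable solid that can be purified free of phosphorus. F1 is then reductively aminated with Me2NH (2 M in THF), AcOH and NaBH(OAc)3 in ClCH2CH2Cl at rt; the iminium re-forms as [(2,5,6-tribromo-1-methyl-1H-indol-3-yl)methylidene]dimethylammonium acetate F2 under buffered conditions and is reduced to 9.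

Step 1 (vicarious substitution; risks are attack at the hindered ortho position and SNAr of the bromine para to NO2). The fallback sets out from 1 and comes back at 4. The nitro group is given up as the director and the carbon is brought in by cross-coupling. Fe/NH4Cl in aqueous EtOH reduces 1 to 3,4-dibromoaniline F3. NIS in MeCN iodinates the only unhindered position ortho to NH2 (para is blocked) to give 4,5-dibromo-2-iodoaniline F4. A chemoselective Negishi coupling of the C–I bond with the Reformatsky reagent BrZnCH2CO2tBu (Pd(PPh3)4, THF, 40 °C; zerovalent palladium inserts into C–I much faster than into C–Br) gives amino ester 4, which is lactamised to 5 under the acid conditions of step 2.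

Step 4 (N-methylation; risks are O-methylation of the ambident lactam anion or quaternisation). The fallback sets out from 3 and comes back at 7. The nitrogen is methylated before the lactam exists, so no ambident anion is involved. Fe/NH4Cl in aqueous EtOH at 60 °C (neutral, so the tert-butyl ester does not lactamise) reduces 3 to amino ester 4, which is isolated. Chan–Lam monomethylation (MeB(OH)2, Cu(OAc)2, pyridine, dioxane, reflux) gives tert-butyl 2-[4,5-dibromo-2-(methylamino)phenyl]acetate F5. TsOH in toluene at 100 °C closes it to 5,6-dibromo-1-methylindolin-2-one F6. Condensation with N,N-dimethylformamide dimethyl acetal as in step 3 then gives 7.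

**Further compounds**
F1 | step 5 | 2,5,6-tribromo-1-methyl-1H-indole-3-carbaldehyde | Cn1c(Br)c(C=O)c2cc(Br)c(Br)cc21
F2 | step 5 | [(2,5,6-tribromo-1-methyl-1H-indol-3-yl)methylidene]dimethylammonium acetate | C[N+](C)=Cc1c(Br)n(C)c2cc(Br)c(Br)cc12.CC(=O)[O-]
F3 | step 1 | 3,4-dibromoaniline | Nc1ccc(Br)c(Br)c1
F4 | step 1 | 4,5-dibromo-2-iodoaniline | Nc1cc(Br)c(Br)cc1I
F5 | step 4 | tert-butyl 2-[4,5-dibromo-2-(methylamino)phenyl]acetate | CNc1cc(Br)c(Br)cc1CC(=O)OC(C)(C)C
F6 | step 4 | 5,6-dibromo-1-methylindolin-2-one | CN1C(=O)Cc2cc(Br)c(Br)cc21
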